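The flavone is disconnected at the O1–C8a bond of the pyranone ring. Ring A is carried as a 2,4-dimethoxyphenyl ketone whose free ortho C–H becomes C8a; this carbon is meta to both the 5- and 7-methoxyls (a 3,5-dimethoxyphenyl ketone would give the 6,8-dimethoxy isomer). A single palladium-catalysed anodic dehydrogenation joins the enol oxygen on the B-ring side to that carbon and closes ring C; it exploits the C8a–H bond of ring A, ortho to C4a and within reach of O1, while the competing C6'–H of ring B is shielded by the 5'-pivalate. The precursor is an acyclic 2-methoxy-1,3-diaryl-propane-1,3-dione that already holds every oxygen substituent.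

Key step: step 5

Remark: the target has no stereocentre, so no stereocontrol is needed. Dione 9 has one configurationally labile centre (racemic) that becomes sp2 in step 5.

Remark: because C8a is meta to both methoxyls, it is not a site where an arene radical cation would be trapped. The ring closure is therefore designed as an inner-sphere, oxygen-directed C–H metalation, with the anode serving only as terminal oxidant.

Step 1
Reactants: 1 2,4-dimethoxybenzaldehyde
Product: 3 2,4-dimethoxyphenol, via 2,4-dimethoxyphenyl formate 2 (not isolated)
Conditions: 30% H2O2, cat. H2SO4, MeOH, rt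
Reagents that add atoms: hydrogen peroxide, OO
Why: Acid-catalysed Dakin oxidation, in which the electron-rich aryl group migrates to oxygen in the peroxy hemiacetal (Baeyer–Villiger-type shift) and the resulting aryl formate is methanolysed in the same flask.

Step 2
Reactants: 3 2,4-dimethoxyphenol; 4 pivaloyl chloride
Product: 5 2,4-dimethoxyphenyl pivalate
Conditions: PivCl, Et3N, cat. DMAP, CH2Cl2, 0 °C to rt
Reagents that add atoms: pivaloyl chloride (4), CC(C)(C)C(=O)Cl
Why: DMAP-catalysed O-acylation of the phenol, installing at the outset a bulky ester that should tolerate Lewis acid, amine base and oxidation and later leaves by mild methanolysis.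

Step 3
Reactants: 5 2,4-dimethoxyphenyl pivalate; 6 methoxyacetyl chloride
Product: 7 5-(2-methoxyacetyl)-2,4-dimethoxyphenyl pivalate
Conditions: SnCl4 (promoter), CH2Cl2, −20 to 0 °C
Reagents that add atoms: methoxyacetyl chloride (6), COCC(=O)Cl
Why: Friedel–Crafts acylation at the ring carbon para to one methoxyl and ortho to the other, the most nucleophilic and least hindered site, with a mild Lewis acid at low temperature to spare the methyl ethers and the ester.

Step 4
Reactants: 7 5-(2-methoxyacetyl)-2,4-dimethoxyphenyl pivalate; 8 2,4-dimethoxybenzoyl chloride
Product: 9 1-(2,4-dimethoxyphenyl)-3-[2,4-dimethoxy-5-(pivaloyloxy)phenyl]-2-methoxypropane-1,3-dione (racemic, configurationally labile)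
Conditions: MgBr2·OEt2 (promoter), i-Pr2NEt, CH2Cl2, rt; dilute aq. HCl work-up
Reagents that add atoms: 2,4-dimethoxybenzoyl chloride (8), COc1ccc(C(=O)Cl)c(OC)c1
Why: Crossed Claisen-type C-acylation by soft enolisation, in which magnesium chelation of the α-methoxy ketone permits deprotonation by an amine base that leaves the pivalate untouched, and the magnesium diketonate of the product resists further acylation.

Step 5
Reactants: 9 1-(2,4-dimethoxyphenyl)-3-[2,4-dimethoxy-5-(pivaloyloxy)phenyl]-2-methoxypropane-1,3-dione
Product: 10 5'-O-pivaloyl-3,5,7,2',4'-pentamethoxyflavone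
Conditions: Pd(OAc)2 (10 mol %), Ac-Gly-OH (20 mol %), KOAc, AcOH, divided cell, graphite-felt anode/Pt cathode, ca. +1.2 V vs Ag/AgCl, 70 °C
Reagents that add atoms: none
Why: Proposed new method: the enolised dione should bind Pd(II) through the oxygen on the B-ring side, acetate-assisted concerted metalation–deprotonation at the free ortho C–H of the 2,4-dimethoxyphenyl ring (acidified by the flanking acyl group and untouched by resonance donation from the two meta methoxyls) should give a seven-membered C,O-palladacycle, and anodic oxidation to Pd(III)/Pd(IV) should trigger C–O reductive elimination while protons are reduced to hydrogen at the cathode. The closest known reaction types are the Pd(II)/Pd(IV) dehydrogenative lactonisation of biaryl-2-carboxylic acids to benzocoumarins, where a carboxylate (here its vinylogue, the enol) sits at the same distance from the arene C–H, and palladium-catalysed anodic C–H acetoxylation of arenes. The pyranone ring closes by reductive elimination from the palladacycle, formally a 6-endo-trig attack of oxygen on the arene carbon, and no stereocentre is created. The step needs selectivity between the two aryl rings: the A-ring C–H has only a hydrogen neighbour, whereas C6'–H of ring B is buttressed by the bulky 5'-pivaloyloxy group, which also keeps that ring less electron-rich. Holding the anode below the potential at which the dimethoxyaryl ketones or the neutral dione are oxidised directly should suppress outer-sphere radical-cation chemistry, which would favour carbons ortho or para to the methoxyls (none of which can close a six-membered ring), and no oxygen-transfer oxidant is present to attack the central carbon. Acetic acid as solvent keeps O,O-chelation of palladium by the diketonate reversible, so that the singly bound form can reach the C–H bond.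

Step 6
Reactants: 10 5'-O-pivaloyl-3,5,7,2',4'-pentamethoxyflavone
Product: 11 5'-hydroxy-3,5,7,2',4'-pentamethoxyflavone
Conditions: K2CO3, MeOH, rt to 40 °C; aq. NH4Cl work-up
Reagents that add atoms: none
Why: Base-mediated transesterification (methanolysis) of the aryl pivalate, under which the methyl ethers and the 3-methoxychromone should be inert.

Compound list
1 | 2,4-dimethoxybenzaldehyde | COc1ccc(C=O)c(OC)c1 | starting material
2 | 2,4-dimethoxyphenyl formate | COc1ccc(OC=O)c(OC)c1 | intermediate
3 | 2,4-dimethoxyphenol | COc1ccc(O)c(OC)c1 | intermediate
4 | pivaloyl chloride | CC(C)(C)C(=O)Cl | starting material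
5 | 2,4-dimethoxyphenyl pivalate | COc1ccc(OC(=O)C(C)(C)C)c(OC)c1 | intermediate
6 | methoxyacetyl chloride | COCC(=O)Cl | starting material
7 | 5-(2-methoxyacetyl)-2,4-dimethoxyphenyl pivalate | COCC(=O)c1cc(OC(=O)C(C)(C)C)c(OC)cc1OC | intermediate
8 | 2,4-dimethoxybenzoyl chloride | COc1ccc(C(=O)Cl)c(OC)c1 | starting material
9 | 1-(2,4-dimethoxyphenyl)-3-[2,4-dimethoxy-5-(pivaloyloxy)phenyl]-2-methoxypropane-1,3-dione (racemic) | COc1ccc(C(=O)C(OC)C(=O)c2cc(OC(=O)C(C)(C)C)c(OC)cc2OC)c(OC)c1 | intermediate
10 | 5'-O-pivaloyl-3,5,7,2',4'-pentamethoxyflavone | COc1cc(OC)c2c(=O)c(OC)c(-c3cc(OC(=O)C(C)(C)C)c(OC)cc3OC)oc2c1 | intermediate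
11 | 5'-hydroxy-3,5,7,2',4'-pentamethoxyflavone | COc1cc(OC)c2c(=O)c(OC)c(-c3cc(O)c(OC)cc3OC)oc2c1 | target

Total step count: 6. Longest linear sequence: 6 steps (1 to 11).

Steps most likely to fail

Step 5. Palladium may be sequestered as an unreactive O,O-chelate, metalation may occur on ring B, or the anode may oxidise the arenes or the enol directly, so that closure fails or goes to the wrong ring. The fallback replaces the C–H bond by a C–Br bond and forms the same O1–C8a bond by known copper-catalysed intramolecular O-arylation of a 1-(2-bromoaryl)-1,3-dione. It sets out from 7. Acylation under the conditions of step 4 with 2-bromo-4,6-dimethoxybenzoyl chloride F1 (from 2-bromo-4,6-dimethoxybenzoic acid and oxalyl chloride) should give 1-(2-bromo-4,6-dimethoxyphenyl)-3-[2,4-dimethoxy-5-(pivaloyloxy)phenyl]-2-methoxypropane-1,3-dione F2. Treatment with CuI, 1,10-phenanthroline and K2CO3 in DMF at 90 °C should then close the pyranone by Ullmann-type enolate O-arylation, returning to the route at 10.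

Step 3. The α-methoxy acylium ion may lose carbon monoxide and alkylate the ring, the Lewis acid may cleave the methyl ether ortho to the new carbonyl, or the pivaloyl group may migrate. The fallback builds the ketone by halogen–metal exchange instead of electrophilic acylation and sets out from 5. Iodination (NIS, cat. TFA, MeCN) at the same ring position should give 5-iodo-2,4-dimethoxyphenyl pivalate F3. Iodine–magnesium exchange (i-PrMgCl·LiCl, THF, −20 °C) should give [2,4-dimethoxy-5-(pivaloyloxy)phenyl]magnesium chloride F4. Its reaction with N-methoxy-N-methyl-2-methoxyacetamide (Weinreb ketone synthesis) returns to the route at 7.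

Step 4. The enolate may be acylated on oxygen, the pivaloyl group may be transferred to the enolate, or the product may be acylated a second time. The fallback makes the C–C bond by aldol addition and sets the oxidation level afterwards; it sets out from 7. The lithium enolate (LiHMDS, THF, −78 °C) should add to aldehyde 1 to give 3-(2,4-dimethoxyphenyl)-3-hydroxy-1-[2,4-dimethoxy-5-(pivaloyloxy)phenyl]-2-methoxypropan-1-one F5 as a mixture of diastereomers. Dess–Martin oxidation of either diastereomer returns to the route at 9.

Further compounds
F1 | step 5 | 2-bromo-4,6-dimethoxybenzoyl chloride | COc1cc(Br)c(C(=O)Cl)c(OC)c1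
F2 | step 5 | 1-(2-bromo-4,6-dimethoxyphenyl)-3-[2,4-dimethoxy-5-(pivaloyloxy)phenyl]-2-methoxypropane-1,3-dione (racemic) | COc1cc(Br)c(C(=O)C(OC)C(=O)c2cc(OC(=O)C(C)(C)C)c(OC)cc2OC)c(OC)c1
F3 | step 3 | 5-iodo-2,4-dimethoxyphenyl pivalate | COc1cc(OC)c(OC(=O)C(C)(C)C)cc1I
F4 | step 3 | [2,4-dimethoxy-5-(pivaloyloxy)phenyl]magnesium chloride | COc1cc(OC)c(OC(=O)C(C)(C)C)cc1[Mg]Cl
F5 | step 4 | 3-(2,4-dimethoxyphenyl)-3-hydroxy-1-[2,4-dimethoxy-5-(pivaloyloxy)phenyl]-2-methoxypropan-1-one (mixture of racemic diastereomers) | COc1ccc(C(O)C(OC)C(=O)c2cc(OC(=O)C(C)(C)C)c(OC)cc2OC)c(OC)c1
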